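**Strategy.** The trans-decalin is cut at C4–C5 and C9–C10, which unfolds it to an acyclic (3R,4S)-epoxy geranylgeranoate. The key step, a Lewis acid-triggered epoxy-polyene cyclization modelled on labdane biosynthesis, closes ring A (C1–C5, C10) through C4–C5 and, in the same cascade, ring B through C9–C10. It sets C4, C5, C9 and C10 from the C3–C4 epoxide and the olefin geometries, and no ring is closed afterwards. It exploits the 1,3-dioxygenation C3–O/C19–O of ring A: a Z allylic alcohol is the handle for asymmetric epoxidation and ends as the axial C19 arm on C4. C3 is then inverted via the ketone.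

Key step: step 8

Remark on numbering: labdane numbering is used throughout (ring A = C1–C5 and C10; ring B = C5–C10; C11–C16 side chain; C17 methyl on C8; C18 methyl and C19 oxygenated carbon on C4; C20 methyl on C10); the target is (3S,4R,5S,9R,10S,13E).
Assumption: (5E,9E)-farnesylacetone is bought as the single E,E isomer; an isomer-mixture grade would first need separation.

Step 1
Reactants: 1 (5E,9E)-farnesylacetone; 2 tert-butyl diethylphosphonoacetate
Product: 3 tert-butyl (2E,6E,10E)-3,7,11,15-tetramethylhexadeca-2,6,10,14-tetraenoate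
Conditions: NaH, THF, 0 °C to rt
Reagents that add atoms: none
Why: Horner–Wadsworth–Emmons olefination of the methyl ketone with the sodium phosphonate should give mainly the 2E enoate (the 2Z isomer is removed by chromatography), and the tert-butyl ester is chosen because it resists the later hydride and Lewis acid steps.

Step 2
Reactants: 3 tert-butyl geranylgeranoate
Product: 5 tert-butyl (2E,6E,10E)-14,15-epoxy-3,7,11,15-tetramethylhexadeca-2,6,10-trienoate (racemic), via bromohydrin 4 (not isolated)
Conditions: NBS, THF/H2O, 0 °C; then K2CO3, MeOH, rt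
Reagents that add atoms: water, O
Why: Electrophilic bromohydrin formation should select the terminal, most electron-rich and least hindered trisubstituted olefin (the enoate olefin is deactivated), and K2CO3 then closes the bromohydrin to the racemic epoxide by intramolecular SN2 displacement (this stereocentre is destroyed in step 3).

Step 3
Reactants: 5 racemic terminal epoxide
Product: 6 tert-butyl (2E,6E,10E)-3,7,11-trimethyl-14-oxotetradeca-2,6,10-trienoate
Conditions: H5IO6, THF/Et2O, 0 °C
Reagents that add atoms: none
Why: Periodic acid opens the epoxide to the vicinal diol and cleaves it in the same flask (Malaprade-type glycol cleavage), which removes the three terminal carbons as acetone and leaves the aldehyde carbon that becomes C3.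

Step 4
Reactants: 6 aldehyde; 7 ethyl 2-[bis(2,2,2-trifluoroethoxy)phosphoryl]propanoate
Product: 8 16-tert-butyl 1-ethyl (2Z,6E,10E,14E)-2,6,10,14-tetramethylhexadeca-2,6,10,14-tetraenedioate
Conditions: KN(SiMe3)2, 18-crown-6, THF, −78 °C
Reagents that add atoms: none
Why: Still–Gennari olefination with the bis(trifluoroethyl) phosphonate under dissociating conditions should give the Z trisubstituted enoate under kinetic control, which places the future C19 carbon cis to the chain.

Step 5
Reactants: 8 Z-enoate diester
Product: 9 tert-butyl (2E,6E,10E,14Z)-16-hydroxy-3,7,11,15-tetramethylhexadeca-2,6,10,14-tetraenoate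
Conditions: iBu2AlH (2.1 equiv), CH2Cl2, −78 °C
Reagents that add atoms: none
Why: 1,2-Reduction with iBu2AlH at −78 °C should consume the ethyl ester of the Z enoate much faster than the bulky tert-butyl ester of the β,β-disubstituted enoate, giving the Z allylic alcohol without touching the olefin geometry.

Step 6
Reactants: 9 Z allylic alcohol
Product: 10 tert-butyl (2E,6E,10E)-13-[(2R,3S)-3-(hydroxymethyl)-3-methyloxiran-2-yl]-3,7,11-trimethyltrideca-2,6,10-trienoate
Conditions: Ti(OiPr)4 (10 mol %), L-(+)-diethyl tartrate (12 mol %), tBuOOH, 4 Å molecular sieves, CH2Cl2, −20 °C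
Reagents that add atoms: tert-butyl hydroperoxide, CC(C)(C)OO
Why: Sharpless asymmetric epoxidation is directed by the allylic hydroxyl (so the three other olefins are untouched), and with L-(+)-diethyl tartrate oxygen should be delivered to the face that gives the (2R,3S)-oxirane, that is C3 R and C4 S in labdane numbering.

Step 7
Reactants: 10 epoxy alcohol
Product: 11 tert-butyl (2E,6E,10E)-13-[(2R,3S)-3-[(tert-butyldimethylsilyloxy)methyl]-3-methyloxiran-2-yl]-3,7,11-trimethyltrideca-2,6,10-trienoate
Conditions: TBSCl, imidazole, DMF, rt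
Reagents that add atoms: tert-butyldimethylsilyl chloride, CC(C)(C)[Si](C)(C)Cl
Why: Silylation of the primary alcohol (imidazole-catalysed silyl transfer) masks the hydroxyl so that it can neither bind the Lewis acid nor open the epoxide in step 8.

Step 8
Reactants: 11 epoxy triene silyl ether
Product: 12 tert-butyl (3R,4R,5S,9R,10S,13E)-19-(tert-butyldimethylsilyloxy)-3-hydroxylabda-7,13-dien-15-oate
Conditions: MeAlCl2 (2.5 equiv), CH2Cl2, −78 °C; then Et3N, aq. NaHCO3
Reagents that add atoms: none
Why: MeAlCl2 binds the epoxide oxygen, the C4–O bond ionises while the C5=C10 olefin attacks C4 from the side opposite to oxygen, the C10 cation is captured by the C8=C9 olefin and the C8 cation loses the axial H7 to leave the C7=C8 olefin; the closest known reaction type is the Lewis acid-promoted epoxy-polyene cyclization that imitates labdane and oxidosqualene cyclases. Ring A closes 6-endo-trig at the C5=C10 olefin with exo opening of the epoxide at its tertiary carbon C4, and ring B closes 6-endo-trig at the C8=C9 olefin. C3 is carried over from the epoxide, C4 is set by inversion combined with the Z geometry (CH2OTBS axial and cis to C20, methyl equatorial), C5 and C10 by anti addition across the E C5=C10 olefin in a chair–chair fold that keeps the C3 oxygen equatorial (trans ring fusion), and C9 by the E C8=C9 olefin, which leaves C11 equatorial. The (3R) epoxide carbon decides which enantiomeric chair–chair fold is used, so the whole array of the ent-labdane series follows from the epoxidation in step 6. The step needs arrest at the bicycle and control of the terminating proton loss: the electron-poor C13=C14 enoate olefin does not attack the C8 cation, and loss of the accessible axial H7 to the endocyclic trisubstituted olefin is expected to be preferred over loss of the hindered H9 or of a C17 hydrogen, minor olefin isomers being removed on AgNO3-impregnated silica.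

Step 9
Reactants: 12 equatorial C3 alcohol
Product: 13 tert-butyl (4R,5S,9R,10S,13E)-19-(tert-butyldimethylsilyloxy)-3-oxolabda-7,13-dien-15-oate
Conditions: Dess–Martin periodinane, CH2Cl2, 0 °C to rt
Reagents that add atoms: none
Why: Dess–Martin oxidation converts the equatorial C3 alcohol into the ketone under neutral conditions that spare the silyl ether, the olefins and the ester, and the adjacent quaternary C4 cannot epimerise.

Step 10
Reactants: 13 C3 ketone
Product: 14 tert-butyl (3S,4R,5S,9R,10S,13E)-19-(tert-butyldimethylsilyloxy)-3-hydroxylabda-7,13-dien-15-oate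
Conditions: LiBH(sBu)3, THF, −78 °C; then NaOH, H2O2, 0 °C
Reagents that add atoms: none
Why: Hydride reduction with the bulky LiBH(sBu)3 should proceed along the equatorial trajectory, because axial approach is blocked by the axial hydrogens on C1 and C5, and so give the axial (3S) alcohol as is usual for 4,4-disubstituted 3-oxo terpenoids, while the β,β-disubstituted enoate resists conjugate reduction at −78 °C.

Step 11
Reactants: 14 axial C3 alcohol
Product: 15 tert-butyl (3S,4R,5S,9R,10S,13E)-3-acetoxy-19-(tert-butyldimethylsilyloxy)labda-7,13-dien-15-oate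
Conditions: Ac2O, DMAP, pyridine, 40 °C
Reagents that add atoms: acetic anhydride, CC(=O)OC(C)=O
Why: DMAP-catalysed acylation (nucleophilic catalysis) esterifies the hindered axial C3 hydroxyl, the only free hydroxyl present.

Step 12
Reactants: 15 acetate silyl ether tert-butyl ester
Product: 17 (3S,4R,5S,9R,10S,13E)-3-acetoxy-19-hydroxylabda-7,13-dien-15-oic acid (CNP0129162.1), via trimethylsilyl ester 16 (not isolated)
Conditions: TMSOTf, 2,6-lutidine, CH2Cl2, 0 °C; then HF·pyridine, THF, 0 °C to rt
Reagents that add atoms: none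
Why: TMSOTf with 2,6-lutidine converts the tert-butyl ester into the trimethylsilyl ester with loss of isobutene without a protic acid that could move the C7=C8 olefin, and fluoride then cleaves both silicon–oxygen bonds (silyl ether and silyl ester cleavage), the acetate being unable to migrate to O19 because O3 and C19 are trans-diaxial.

**Compound list**

1 | (5E,9E)-6,10,14-trimethylpentadeca-5,9,13-trien-2-one ((E,E)-farnesylacetone) | CC(=O)CC/C=C(\C)CC/C=C(\C)CCC=C(C)C | starting material
2 | tert-butyl 2-(diethoxyphosphoryl)acetate (tert-butyl diethylphosphonoacetate) | CCOP(=O)(OCC)CC(=O)OC(C)(C)C | starting material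
3 | tert-butyl (2E,6E,10E)-3,7,11,15-tetramethylhexadeca-2,6,10,14-tetraenoate | CC(C)=CCC/C(C)=C/CC/C(C)=C/CC/C(C)=C/C(=O)OC(C)(C)C | intermediate
4 | tert-butyl (2E,6E,10E)-14-bromo-15-hydroxy-3,7,11,15-tetramethylhexadeca-2,6,10-trienoate (racemic) | CC(C)(O)C(Br)CC/C(C)=C/CC/C(C)=C/CC/C(C)=C/C(=O)OC(C)(C)C | intermediate (not isolated)
5 | tert-butyl (2E,6E,10E)-14,15-epoxy-3,7,11,15-tetramethylhexadeca-2,6,10-trienoate (racemic) | CC1(C)OC1CC/C(C)=C/CC/C(C)=C/CC/C(C)=C/C(=O)OC(C)(C)C | intermediate
6 | tert-butyl (2E,6E,10E)-3,7,11-trimethyl-14-oxotetradeca-2,6,10-trienoate | O=CCC/C(C)=C/CC/C(C)=C/CC/C(C)=C/C(=O)OC(C)(C)C | intermediate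
7 | ethyl 2-[bis(2,2,2-trifluoroethoxy)phosphoryl]propanoate | CCOC(=O)C(C)P(=O)(OCC(F)(F)F)OCC(F)(F)F | starting material
8 | 16-tert-butyl 1-ethyl (2Z,6E,10E,14E)-2,6,10,14-tetramethylhexadeca-2,6,10,14-tetraenedioate | CCOC(=O)/C(C)=C\CC/C(C)=C/CC/C(C)=C/CC/C(C)=C/C(=O)OC(C)(C)C | intermediate
9 | tert-butyl (2E,6E,10E,14Z)-16-hydroxy-3,7,11,15-tetramethylhexadeca-2,6,10,14-tetraenoate | OC/C(C)=C\CC/C(C)=C/CC/C(C)=C/CC/C(C)=C/C(=O)OC(C)(C)C | intermediate
10 | tert-butyl (2E,6E,10E)-13-[(2R,3S)-3-(hydroxymethyl)-3-methyloxiran-2-yl]-3,7,11-trimethyltrideca-2,6,10-trienoate | OC[C@]1(C)O[C@@H]1CC/C(C)=C/CC/C(C)=C/CC/C(C)=C/C(=O)OC(C)(C)C | intermediate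
11 | tert-butyl (2E,6E,10E)-13-[(2R,3S)-3-[(tert-butyldimethylsilyloxy)methyl]-3-methyloxiran-2-yl]-3,7,11-trimethyltrideca-2,6,10-trienoate | CC(C)(C)[Si](C)(C)OC[C@]1(C)O[C@@H]1CC/C(C)=C/CC/C(C)=C/CC/C(C)=C/C(=O)OC(C)(C)C | intermediate
12 | tert-butyl (3R,4R,5S,9R,10S,13E)-19-(tert-butyldimethylsilyloxy)-3-hydroxylabda-7,13-dien-15-oate (3-OH equatorial; CH2OTBS axial on C4, cis to C20; trans ring fusion) | O[C@@H]1CC[C@]2(C)[C@H](CC=C(C)[C@H]2CC/C(C)=C/C(=O)OC(C)(C)C)[C@]1(C)CO[Si](C)(C)C(C)(C)C | intermediate
13 | tert-butyl (4R,5S,9R,10S,13E)-19-(tert-butyldimethylsilyloxy)-3-oxolabda-7,13-dien-15-oate | O=C1CC[C@]2(C)[C@H](CC=C(C)[C@H]2CC/C(C)=C/C(=O)OC(C)(C)C)[C@]1(C)CO[Si](C)(C)C(C)(C)C | intermediate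
14 | tert-butyl (3S,4R,5S,9R,10S,13E)-19-(tert-butyldimethylsilyloxy)-3-hydroxylabda-7,13-dien-15-oate (3-OH axial) | O[C@H]1CC[C@]2(C)[C@H](CC=C(C)[C@H]2CC/C(C)=C/C(=O)OC(C)(C)C)[C@]1(C)CO[Si](C)(C)C(C)(C)C | intermediate
15 | tert-butyl (3S,4R,5S,9R,10S,13E)-3-acetoxy-19-(tert-butyldimethylsilyloxy)labda-7,13-dien-15-oate | CC(=O)O[C@H]1CC[C@]2(C)[C@H](CC=C(C)[C@H]2CC/C(C)=C/C(=O)OC(C)(C)C)[C@]1(C)CO[Si](C)(C)C(C)(C)C | intermediate
16 | trimethylsilyl (3S,4R,5S,9R,10S,13E)-3-acetoxy-19-(tert-butyldimethylsilyloxy)labda-7,13-dien-15-oate | CC(=O)O[C@H]1CC[C@]2(C)[C@H](CC=C(C)[C@H]2CC/C(C)=C/C(=O)O[Si](C)(C)C)[C@]1(C)CO[Si](C)(C)C(C)(C)C | intermediate (not isolated)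
17 | (3S,4R,5S,9R,10S,13E)-3-acetoxy-19-hydroxylabda-7,13-dien-15-oic acid (CNP0129162.1) | CC(=O)O[C@H]1CC[C@]2(C)[C@H](CC=C(C)[C@H]2CC/C(C)=C/C(=O)O)[C@]1(C)CO | target

**Step count.** Total: 12 steps. Longest linear sequence: 12 steps (from 1).

**Steps most likely to fail**

1. Step 8 (key step). The terminating proton loss from the C8 cation may be unselective, giving the exocyclic 8(17) or the tetrasubstituted 8(9) olefin beside the 7-ene. The activated epoxide may also collapse by a 1,2-hydride shift before C5 attacks. Fallback: olefin placement is taken out of the cyclization. Starting from 11, the cyclization mixture is not resolved. The exocyclic isomer tert-butyl (3R,4R,5S,9R,10S,13E)-19-(tert-butyldimethylsilyloxy)-3-hydroxylabda-8(17),13-dien-15-oate F1 that accompanies 12 is moved into the ring by RhCl3·3H2O-catalysed double-bond migration (EtOH, 70 °C). This is a known hydride addition–elimination isomerization that shifts an exocyclic methylene toward the less hindered allylic CH2 (C7) and should stop at the trisubstituted olefin. The route is rejoined at 12.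

2. Step 5. Discrimination between the two ester groups may be incomplete, with partial reduction of the tert-butyl enoate. Fallback: the ester detour is avoided. Starting from 6, Stork–Zhao-type Wittig olefination with (1-iodoethylidene)triphenylphosphorane (from ethyltriphenylphosphonium iodide, nBuLi, I2, then NaN(SiMe3)2, THF, −78 °C) should give the Z vinyl iodide tert-butyl (2E,6E,10E,14Z)-15-iodo-3,7,11-trimethylhexadeca-2,6,10,14-tetraenoate F2. Stille coupling of F2 with Bu3SnCH2OH (Pd(PPh3)4, dioxane, 80 °C) replaces iodine by CH2OH with retention of geometry. The route is rejoined at 9, bypassing 8.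

3. Step 10. Facial selectivity of hydride delivery may be poor, because the equatorial trajectory passes the axial CH2OTBS arm on C4. Fallback: the hydride is delivered from that arm instead. Starting from 13, HF·pyridine (THF) removes the silyl group to give tert-butyl (4R,5S,9R,10S,13E)-19-hydroxy-3-oxolabda-7,13-dien-15-oate F3. Evans–Saksena reduction with Me4NBH(OAc)3 (MeCN/AcOH, −20 °C) transfers hydride intramolecularly from the C19 alkoxyborohydride to the same face of C3 and should give the anti 1,3-diol tert-butyl (3S,4R,5S,9R,10S,13E)-3,19-dihydroxylabda-7,13-dien-15-oate F4, with the 3-OH axial. Selective silylation of the primary hydroxyl (TBSCl, imidazole, DMF, 0 °C) rejoins the route at 14.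

Further compounds
F1 | step 8 | tert-butyl (3R,4R,5S,9R,10S,13E)-19-(tert-butyldimethylsilyloxy)-3-hydroxylabda-8(17),13-dien-15-oate | O[C@@H]1CC[C@]2(C)[C@H](CCC(=C)[C@H]2CC/C(C)=C/C(=O)OC(C)(C)C)[C@]1(C)CO[Si](C)(C)C(C)(C)C
F2 | step 5 | tert-butyl (2E,6E,10E,14Z)-15-iodo-3,7,11-trimethylhexadeca-2,6,10,14-tetraenoate | I/C(C)=C\CC/C(C)=C/CC/C(C)=C/CC/C(C)=C/C(=O)OC(C)(C)C
F3 | step 10 | tert-butyl (4R,5S,9R,10S,13E)-19-hydroxy-3-oxolabda-7,13-dien-15-oate | O=C1CC[C@]2(C)[C@H](CC=C(C)[C@H]2CC/C(C)=C/C(=O)OC(C)(C)C)[C@]1(C)CO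
F4 | step 10 | tert-butyl (3S,4R,5S,9R,10S,13E)-3,19-dihydroxylabda-7,13-dien-15-oate | O[C@H]1CC[C@]2(C)[C@H](CC=C(C)[C@H]2CC/C(C)=C/C(=O)OC(C)(C)C)[C@]1(C)CO
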